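**Retrosynthetic overview**
- Target 17 comes from its phenol silyl ether 16 by buffered fluoride desilylation.
- The strategy rests on the unsymmetrical dialkyl ketone C8, which sits between the C7 methylene of the tether and the C9 methylene of the pentyl chain (numbering from the benzylic carbon C1). Both C7–C8 and C8–C9 are made in one operation from primary iodide 11, carbon monoxide 15 and B-pentyl-9-BBN 14.
- Iodide 11 comes from chloro acetate 10 and chloro alcohol 9. The C1–aryl bond of 9 comes from Cu-catalysed opening of (R)-2-(5-chloropentyl)oxirane 7 by the aryl Grignard reagent made from 2.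
- Epoxide 7 comes from (R)-epichlorohydrin 4 and 4-chlorobutylmagnesium bromide. The C2 stereocentre is taken from the chiral pool and its C–O bond is never broken.
- No ring is formed anywhere in the route; the benzene ring is bought with 1.

Key step: step 8

Remark: the C2 stereocentre of the target is assigned (R) (OAc > CH2Ar > chain CH2 > H); 9-BBN is drawn as the monomer although it is handled as its dimer.

**Step 1**
Reactants: 1 3-bromo-5-methoxyphenol
Product: 2 (3-bromo-5-methoxyphenoxy)(tert-butyl)dimethylsilane
Conditions: TBSCl, imidazole, DMF, rt
Reagents that add atoms: tert-butyldimethylsilyl chloride, CC(C)(C)[Si](C)(C)Cl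
Why: Imidazole-promoted O-silylation of a phenol masks the acidic OH for the organomagnesium step and for the base-mediated coupling later on.

**Step 2**
Reactants: 3 1-bromo-4-chlorobutane; 4 (R)-epichlorohydrin
Product: 6 (R)-1,7-dichloroheptan-2-ol, via 4-chlorobutylmagnesium bromide 5 (not isolated)
Conditions: Mg, THF, 20–30 °C; then CuI (10 mol %), 4, THF, −40 → −20 °C; cold aq NH4Cl
Reagents that add atoms: none
Why: Magnesium inserts selectively into the C–Br bond, and the primary Grignard reagent then opens the oxirane of 4 at its unsubstituted carbon (Cu-catalysed SN2 epoxide opening), so the stereocentre is carried over unchanged from the chiral pool.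

**Step 3**
Reactants: 6 (R)-1,7-dichloroheptan-2-ol
Product: 7 (R)-2-(5-chloropentyl)oxirane
Conditions: powdered NaOH, Et2O, rt
Reagents that add atoms: none
Why: Intramolecular Williamson etherification of the 1,2-chlorohydrin (3-exo-tet) closes the oxirane on the former chloromethyl carbon without touching the C2–O bond, so configuration is retained, and the remote primary chloride is inert to hydroxide at room temperature.

**Step 4**
Reactants: 2 (3-bromo-5-methoxyphenoxy)(tert-butyl)dimethylsilane; 7 (R)-2-(5-chloropentyl)oxirane
Product: 9 (R)-1-[3-(tert-butyldimethylsilyloxy)-5-methoxyphenyl]-7-chloroheptan-2-ol, via [3-(tert-butyldimethylsilyloxy)-5-methoxyphenyl]magnesium bromide 8 (not isolated)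
Conditions: Mg, cat. I2, THF, 50 °C; then CuI (10 mol %), 7, THF, −30 → 0 °C; aq NH4Cl
Reagents that add atoms: none
Why: Cu-catalysed ring opening of a monosubstituted epoxide by an aryl Grignard reagent proceeds by SN2 attack at the terminal CH2, forming the aryl–C1 bond while leaving the C2 stereocentre and the unreactive primary chloride untouched.

**Step 5**
Reactants: 9 (R)-1-[3-(tert-butyldimethylsilyloxy)-5-methoxyphenyl]-7-chloroheptan-2-ol
Product: 10 (R)-1-[3-(tert-butyldimethylsilyloxy)-5-methoxyphenyl]-7-chloroheptan-2-yl acetate
Conditions: Ac2O, pyridine, DMAP (cat.), CH2Cl2, 0 °C → rt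
Reagents that add atoms: acetic anhydride, CC(=O)OC(C)=O
Why: DMAP-catalysed O-acylation of the secondary alcohol does not involve the stereogenic carbon, so configuration is retained, and the aryl silyl ether and alkyl chloride are inert.

**Step 6**
Reactants: 10 (R)-1-[3-(tert-butyldimethylsilyloxy)-5-methoxyphenyl]-7-chloroheptan-2-yl acetate
Product: 11 (R)-1-[3-(tert-butyldimethylsilyloxy)-5-methoxyphenyl]-7-iodoheptan-2-yl acetate
Conditions: NaI (excess), butan-2-one, 80 °C, dark
Reagents that add atoms: sodium iodide, [Na+].[I-]
Why: Finkelstein halide exchange (SN2 at the primary carbon) is driven by precipitation of NaCl from the ketone solvent, and the secondary acetate and the silyl ether are stable under these neutral conditions.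

**Step 7**
Reactants: 12 pent-1-ene; 13 9-borabicyclo[3.3.1]nonane (9-BBN)
Product: 14 B-pentyl-9-borabicyclo[3.3.1]nonane
Conditions: THF, 0 °C → rt; solution used as such
Reagents that add atoms: none
Why: Anti-Markovnikov hydroboration of a terminal alkene with 9-BBN places boron on the terminal carbon and gives the B-primary-alkyl borane needed for selective alkyl transfer.

**Step 8**
Reactants: 11 (R)-1-[3-(tert-butyldimethylsilyloxy)-5-methoxyphenyl]-7-iodoheptan-2-yl acetate; 14 B-pentyl-9-borabicyclo[3.3.1]nonane; 15 carbon monoxide
Product: 16 (R)-1-[3-(tert-butyldimethylsilyloxy)-5-methoxyphenyl]-8-oxotridecan-2-yl acetate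
Conditions: Pd(PPh3)4 (5 mol %), K3PO4 (3 equiv), 14 (1.5 equiv), CO (1 atm), benzene/THF, hν (tungsten lamp), rt
Reagents that add atoms: none
Why: This is the known light-promoted, palladium-catalysed carbonylative Suzuki–Miyaura coupling of an iodoalkane with a 9-alkyl-9-BBN, and 11 is an unhindered primary iodide of the substrate class for which it is established. Irradiation drives electron transfer from zerovalent palladium to the C7–I bond, the primary C7 radical captures CO, and the acyl radical recombines with palladium to give an acyl iodide complex of divalent palladium. Phosphate-activated 14 then transfers its primary pentyl group, and reductive elimination forms C8–C9 and returns zerovalent palladium. No ring is closed and no stereocentre is created; C2 lies five atoms from the reacting carbon and its C–O bond is untouched. The selectivity needed is carbonylative over direct alkyl–alkyl coupling and over beta-hydride elimination; it should be secured by the radical entry (no alkylpalladium with beta-hydrogens), by fast CO capture under the CO atmosphere and by 9-BBN transferring only its primary alkyl group. The phenol is silylated so that no phenoxide can intercept the acylpalladium, and the acetate should tolerate anhydrous K3PO4 at room temperature.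

**Step 9**
Reactants: 16 (R)-1-[3-(tert-butyldimethylsilyloxy)-5-methoxyphenyl]-8-oxotridecan-2-yl acetate
Product: 17 (R)-1-(3-hydroxy-5-methoxyphenyl)-8-oxotridecan-2-yl acetate
Conditions: TBAF, AcOH (1:1), THF, 0 °C
Reagents that add atoms: none
Why: Fluoride-mediated cleavage of the aryl silyl ether (driven by Si–F bond formation) is buffered with acetic acid so that the phenoxide is protonated at once and cannot cause acetyl transfer or enolate chemistry at the ketone, leaving the secondary acetate intact.

**Compound list**
1 | 3-bromo-5-methoxyphenol | COc1cc(O)cc(Br)c1 | starting material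
2 | (3-bromo-5-methoxyphenoxy)(tert-butyl)dimethylsilane | COc1cc(O[Si](C)(C)C(C)(C)C)cc(Br)c1 | intermediate
3 | 1-bromo-4-chlorobutane | ClCCCCBr | starting material
4 | (R)-epichlorohydrin [(R)-2-(chloromethyl)oxirane] | ClC[C@H]1CO1 | starting material
5 | 4-chlorobutylmagnesium bromide | ClCCCC[Mg]Br | intermediate
6 | (R)-1,7-dichloroheptan-2-ol | ClC[C@H](O)CCCCCCl | intermediate
7 | (R)-2-(5-chloropentyl)oxirane | ClCCCCC[C@@H]1CO1 | intermediate
8 | [3-(tert-butyldimethylsilyloxy)-5-methoxyphenyl]magnesium bromide | COc1cc(O[Si](C)(C)C(C)(C)C)cc([Mg]Br)c1 | intermediate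
9 | (R)-1-[3-(tert-butyldimethylsilyloxy)-5-methoxyphenyl]-7-chloroheptan-2-ol | ClCCCCC[C@H](Cc1cc(O[Si](C)(C)C(C)(C)C)cc(OC)c1)O | intermediate
10 | (R)-1-[3-(tert-butyldimethylsilyloxy)-5-methoxyphenyl]-7-chloroheptan-2-yl acetate | ClCCCCC[C@H](Cc1cc(O[Si](C)(C)C(C)(C)C)cc(OC)c1)OC(C)=O | intermediate
11 | (R)-1-[3-(tert-butyldimethylsilyloxy)-5-methoxyphenyl]-7-iodoheptan-2-yl acetate | ICCCCC[C@H](Cc1cc(O[Si](C)(C)C(C)(C)C)cc(OC)c1)OC(C)=O | intermediate
12 | pent-1-ene | C=CCCC | starting material
13 | 9-borabicyclo[3.3.1]nonane (9-BBN) | B1C2CCCC1CCC2 | starting material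
14 | B-pentyl-9-borabicyclo[3.3.1]nonane | CCCCCB1C2CCCC1CCC2 | intermediate
15 | carbon monoxide | [C-]#[O+] | starting material
16 | (R)-1-[3-(tert-butyldimethylsilyloxy)-5-methoxyphenyl]-8-oxotridecan-2-yl acetate | CCCCCC(=O)CCCCC[C@H](Cc1cc(O[Si](C)(C)C(C)(C)C)cc(OC)c1)OC(C)=O | intermediate
17 | (R)-1-(3-hydroxy-5-methoxyphenyl)-8-oxotridecan-2-yl acetate | CCCCCC(=O)CCCCC[C@H](Cc1cc(O)cc(OC)c1)OC(C)=O | target

**Step count**
Total: 9 steps. Longest linear sequence: 7 steps (steps 2, 3, 4, 5, 6, 8, 9).

**Steps most likely to fail, with fallbacks**

1. Step 8. The C7 radical may capture CO too slowly, so that the iodide is reduced or dehydrohalogenated or couples directly with the pentyl group; the aryl silyl ether may also erode under the basic heterogeneous conditions. The fallback gives up the CO linchpin and forms C7–C8 by acylation. It sets out from iodide 11: zinc insertion (Zn dust activated with 1,2-dibromoethane and TMSCl, THF, 40 °C) should give [(R)-6-acetoxy-7-[3-(tert-butyldimethylsilyloxy)-5-methoxyphenyl]heptyl]zinc iodide F1, an organozinc that tolerates the acetate and silyl ether. Negishi acylation of F1 with hexanoyl chloride (CCCCCC(Cl)=O) under Pd(PPh3)4 catalysis in THF then comes back to the route at 16.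

2. Step 4. The electron-rich aryl bromide may form its Grignard reagent sluggishly, or magnesium halide may open the epoxide to a halohydrin faster than the C–C bond forms. The fallback changes the nucleophile and the mode of activation. It sets out from 2 and 7: bromine–lithium exchange on 2 with n-BuLi (THF, −78 °C) should give [3-(tert-butyldimethylsilyloxy)-5-methoxyphenyl]lithium F2, which is added to epoxide 7 in the presence of BF3·OEt2 at −78 °C (Lewis-acid-promoted organolithium opening at the terminal carbon). Aqueous work-up comes back to the route at 9.

3. Step 2. The ω-chloroalkyl Grignard reagent may self-couple or cyclise, the magnesium alkoxide may close to an epoxide in the flask and add a second time, or partial attack at the chloromethyl carbon may erode enantiopurity. The fallback replaces the chiral-pool opening by a kinetic resolution. It sets out from 3: coupling with allylmagnesium bromide (C=CC[Mg]Br) under Li2CuCl4 catalysis in THF at 0 °C, selective for the bromide, should give 7-chlorohept-1-ene F3. Epoxidation with mCPBA in CH2Cl2 gives racemic 2-(5-chloropentyl)oxirane F4. Hydrolytic kinetic resolution with (R,R)-(salen)Co(OAc) (salen = N,N'-bis(3,5-di-tert-butylsalicylidene)-1,2-cyclohexanediamine) and 0.55 equiv of water is expected to hydrolyse the (S)-epoxide to its diol and leave the (R)-epoxide, which is distilled off; this sense of selectivity is assumed from the general behaviour of the (R,R) catalyst and should be confirmed. The sequence comes back to the route at 7.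

**Further compounds**
F1 | step 8 | [(R)-6-acetoxy-7-[3-(tert-butyldimethylsilyloxy)-5-methoxyphenyl]heptyl]zinc iodide | I[Zn]CCCCC[C@H](Cc1cc(O[Si](C)(C)C(C)(C)C)cc(OC)c1)OC(C)=O
F2 | step 4 | [3-(tert-butyldimethylsilyloxy)-5-methoxyphenyl]lithium | [Li]c1cc(OC)cc(O[Si](C)(C)C(C)(C)C)c1
F3 | step 2 | 7-chlorohept-1-ene | ClCCCCCC=C
F4 | step 2 | racemic 2-(5-chloropentyl)oxirane | ClCCCCCC1CO1
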